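**Assumption (remark on the chemistry):** compounds 1, 2, 4, 9 and 12 are taken as commercial. Carbinol 3 is used as the racemate because its stereocentre is destroyed in step 2. All triene-containing compounds are handled under argon with exclusion of light. The route has not been run; every outcome below is a prediction.

## Structural features

The target is a 1-O-alkyl-2-O-acyl-sn-glycerol: glycerol O1 carries an unbranched C12 chain as an ether, O2 a 4-hydroxybenzoyl ester and O3 is a free hydroxyl; the only ring is the para-disubstituted benzene ring. The single stereocentre is glycerol C2 (S), flanked by two CH2–O groups that differ only in what sits on oxygen, so the route must tell three similar oxygens apart. The chain holds a conjugated (4E,6E,8E)-triene, C4 to C9, insulated on both sides by sp3 carbons (C3 and C10), so three stereogenic double bonds must be set with no carbonyl or aryl group in conjugation to steer geometry. Fragile groups are the triene (acid, light, radicals, oxidants; hydrogenolysis is excluded), the secondary aroate next to a free primary hydroxyl (O2→O3 acyl migration is downhill under base and acid) and the free phenol. The real difficulty is the geometrically pure, unactivated triene; the second is to free O3–H last without moving the ester. The key step exploits the fact that C1–C2–C3–C4=C5 is a γ,δ-unsaturated acyl retron once C1 is at the acid oxidation level, so a Claisen rearrangement can make the C2–C3 bond and the C4=C5 double bond together, while C5–C12 is the skeleton of a commercial (2E,4E)-dienal. In one sentence: an orthoester Claisen rearrangement of the racemic dienyl vinyl carbinol 3 delivers the complete (E,E,E)-C12 chain as ester 7.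

## Logic of the disconnections

**15 from 14.** The O3–CPh3 bond is cut. The primary hydroxyl is released last so that the ester on O2 never sits beside a free hydroxyl while any base or nucleophile is present. The forward step must remove the trityl group with catalytic acid at low temperature, faster than the acyl group can migrate or the triene can be protonated.

**14 from 13.** The phenolic O–acetyl bond is cut. The phenol must be masked during acylation, and unmasking it while O3 is still blocked removes any chance of migration at that stage. The forward step must distinguish an aryl acetate from a secondary alkyl aroate.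

**13 from 11 and 12.** The acyl C–O bond at glycerol O2 is cut. This separates the aromatic unit from the lipid; C2 is not touched, so its configuration passes through unchanged. The forward step must acylate a secondary hydroxyl flanked by a bulky trityloxymethyl group.

**11 from 8 and 9 (through 10).** The glycerol C1–O ether bond is cut. This separates the whole C12 chain from a three-carbon chiral-pool epoxide that supplies the C2 configuration and differentiates all three glycerol oxygens in one operation. The forward step needs alkoxide 10 to attack only the terminal epoxide carbon, under conditions that leave the triene alone.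

**8 from 7.** Only the oxidation level of C1 is changed (ester to primary alcohol); no skeletal bond is cut. The forward step needs a hydride source that does not touch the triene.

**7 from 3 and 4 (through 5 and 6), the key disconnection.** The C2–C3 σ bond is cut and the C4=C5 double bond is transposed to a terminal vinyl group with oxygen on C5 (retro-[3,3]). A triene ester with three defined double bonds becomes a dienyl vinyl carbinol whose only new stereo element is irrelevant, plus a two-carbon orthoester. The forward step must choose the vinyl arm over the dienyl arm, give the E double bond, and outrun ionisation of the doubly allylic C–O bond.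

**3 from 1 and 2.** The C–C bond between the carbinol carbon and the vinyl group (the future C4–C5 bond of the target) is cut. This leads back to a commercial dienal that already holds the 6E and 8E double bonds and the propyl tail. The forward step needs 1,2-addition in preference to conjugate addition.

## Other disconnections considered

**Alternative 1:** cut at C4=C5, the disconnection that comes to mind first. The forward key step would be a Wittig olefination of 1 with the ylide from (4-hydroxybutyl)triphenylphosphonium bromide A1. An unstabilised ylide is Z-selective under kinetic control, so the expected product is (4Z,6E,8E)-dodeca-4,6,8-trien-1-ol A2, which would then have to be equilibrated toward 8. For a dialkyl triene with no conjugating end group the all-E isomer is favoured only modestly at equilibrium, and the remaining geometric isomers should be hard to separate from 8. The chosen plan sets C4=C5 in a closed chair transition state instead of correcting it afterwards, at a cost of one step more.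

**Alternative 2:** cut the C3–C4 sp3–sp2 bond. The forward key step would be a B-alkyl Suzuki–Miyaura coupling of the 9-BBN adduct of allyl ether A4, (2R)-1-(prop-2-en-1-yloxy)-3-(triphenylmethoxy)propan-2-ol, with (1E,3E,5E)-1-iodonona-1,3,5-triene A3 (from 1 by Takai iodo-olefination), giving 11 directly. It is convergent and short. However, the C4=C5 geometry again rests on reagent control in an olefination of a conjugated aldehyde, A3 is a light- and heat-sensitive iodotriene, stoichiometric chromium(II) is needed, and the free hydroxyl of A4 consumes borane. It is also a cross-coupling that many would draw, so it fails the first test.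

**Alternative 3:** cut the glycerol C1–O bond and treat C3–O3 as the other half of an oxetane. The forward key step would be a desymmetrising opening of oxetan-3-yl 4-hydroxybenzoate A5 by the hydroxyl of 8 under a chiral Brønsted acid, which would form the ether, set C2 and release O3–H to give 15 in one step. The ester carbonyl on oxetane C3 is placed for five-membered participation at the activated CH2. The resulting dioxolanylium ion can collapse onto the released hydroxyl to the achiral bicyclic orthoester A6, 4-(2,6,7-trioxabicyclo[2.2.1]heptan-1-yl)phenol, which would erase the distinction between the enantiotopic CH2 groups and scramble the acyl position. An intermolecular alcohol nucleophile has no close precedent in this mode, the acyloxy group deactivates the oxetane inductively, and an acid strong enough would threaten the triene. Since C2 comes cheaply from the chiral pool, the risk buys little.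

Key step: step 2

## Route

**Step 1**
Reactants: 1 (2E,4E)-octa-2,4-dienal; 2 vinylmagnesium bromide
Product: 3 rac-(4E,6E)-deca-1,4,6-trien-3-ol
Conditions: vinylMgBr (1.2 equiv), THF, −78 to 0 °C; aq. NH4Cl
Reagents that add atoms: vinylmagnesium bromide, C=C[Mg]Br
Why: 1,2-addition of a Grignard reagent to a conjugated aldehyde; hard vinyl Grignard reagents attack the carbonyl carbon of enals in preference to conjugate addition, and the carbinol centre is formed racemic on purpose because step 2 destroys it.

**Step 2**
Reactants: 3 rac-(4E,6E)-deca-1,4,6-trien-3-ol; 4 triethyl orthoacetate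
Product: 7 ethyl (4E,6E,8E)-dodeca-4,6,8-trienoate, via mixed orthoester 5 (not isolated), via ketene acetal 6 (not isolated)
Conditions: MeC(OEt)3 (6 equiv), EtCO2H (5 mol%), 135–140 °C, EtOH distilled off
Reagents that add atoms: triethyl orthoacetate, CC(OCC)(OCC)OCC
Why: Johnson orthoester Claisen rearrangement: acid-catalysed exchange of one ethoxy group of 4 by the hydroxyl of 3 gives 5, loss of ethanol gives ketene acetal 6, and 6 undergoes a concerted suprafacial [3,3]-sigmatropic shift in which the C2–C3 bond forms as the carbinol C–O bond breaks and the ester carbonyl appears. The closest known reaction type is the orthoester Claisen rearrangement of secondary divinyl carbinols to (4E)-4,6-dienoates; here the dienyl arm is one double bond longer. No ring is closed and no stereocentre is formed; the carbinol centre of 3 is destroyed, so both enantiomers converge on one achiral product. The new C4=C5 double bond should be E because the chair transition state places the dienyl substituent on the carbinol carbon equatorial, the axial alternative meeting a 1,3-diaxial clash with the ethoxy group on the ketene acetal carbon. The step needs regioselection between the two allylic arms of 6: bonding at the unsubstituted vinyl CH2 is sterically open and gives the fully conjugated triene, whereas bonding at C5 of the dienyl arm is to a substituted internal carbon and interrupts conjugation. The existing 4E and 6E double bonds of 3 lie outside the six-atom array and keep their geometry. A weak acid in catalytic amount and removal of ethanol should keep ionisation of the doubly allylic C–O bond slower than rearrangement.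

**Step 3**
Reactants: 7 ethyl (4E,6E,8E)-dodeca-4,6,8-trienoate
Product: 8 (4E,6E,8E)-dodeca-4,6,8-trien-1-ol
Conditions: LiAlH4, Et2O, 0 °C; Fieser work-up
Reagents that add atoms: none
Why: Hydride reduction of an ester to the primary alcohol; LiAlH4 does not reduce a triene that is not conjugated to the carbonyl group, so the three double-bond geometries are kept.

**Step 4**
Reactants: 8 (4E,6E,8E)-dodeca-4,6,8-trien-1-ol; 9 (2R)-2-[(triphenylmethoxy)methyl]oxirane [(R)-glycidyl trityl ether]
Product: 11 (2R)-1-[(4E,6E,8E)-dodeca-4,6,8-trien-1-yloxy]-3-(triphenylmethoxy)propan-2-ol, via sodium alkoxide 10 (not isolated)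
Conditions: NaH, DMF, 0 °C to rt; then 9 (1.2 equiv), 60 °C; aq. NH4Cl
Reagents that add atoms: (R)-glycidyl trityl ether, C1[C@@H](O1)COC(c2ccccc2)(c2ccccc2)c2ccccc2
Why: Base-mediated SN2 opening of a terminal epoxide by a primary alkoxide at the unsubstituted CH2, the standard entry to 1-O-alkyl-3-O-trityl-glycerols; C2 of 9 is not touched, so its configuration is carried unchanged into 11, and a trityl ether cannot migrate to the new alkoxide.

**Step 5**
Reactants: 11 (2R)-1-[(4E,6E,8E)-dodeca-4,6,8-trien-1-yloxy]-3-(triphenylmethoxy)propan-2-ol; 12 4-(acetyloxy)benzoyl chloride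
Product: 13 (2R)-1-[(4E,6E,8E)-dodeca-4,6,8-trien-1-yloxy]-3-(triphenylmethoxy)propan-2-yl 4-(acetyloxy)benzoate
Conditions: 12 (1.5 equiv), pyridine, DMAP (cat.), CH2Cl2, 0 °C to rt
Reagents that add atoms: 4-(acetyloxy)benzoyl chloride, CC(=O)Oc1ccc(cc1)C(Cl)=O
Why: DMAP-catalysed acylation of a secondary alcohol by an aroyl chloride; the phenol is masked as its acetate so the acid chloride cannot self-condense, and the C2–O bond is not broken, so the configuration is retained.

**Step 6**
Reactants: 13 (2R)-1-[(4E,6E,8E)-dodeca-4,6,8-trien-1-yloxy]-3-(triphenylmethoxy)propan-2-yl 4-(acetyloxy)benzoate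
Product: 14 (2R)-1-[(4E,6E,8E)-dodeca-4,6,8-trien-1-yloxy]-3-(triphenylmethoxy)propan-2-yl 4-hydroxybenzoate
Conditions: pyrrolidine (2 equiv), THF, 0 °C; pH 7 buffer
Reagents that add atoms: none
Why: Chemoselective aminolysis of an aryl acetate; phenoxide is a far better leaving group than a secondary alkoxide, so the amine should cleave the acetate and leave the alkyl aroate, and because O3 is still tritylated no hydroxyl is available for acyl migration.

**Step 7**
Reactants: 14 (2R)-1-[(4E,6E,8E)-dodeca-4,6,8-trien-1-yloxy]-3-(triphenylmethoxy)propan-2-yl 4-hydroxybenzoate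
Product: 15 (2S)-1-[(4E,6E,8E)-dodeca-4,6,8-trien-1-yloxy]-3-hydroxypropan-2-yl 4-hydroxybenzoate
Conditions: TsOH·H2O (10 mol%), MeOH/CH2Cl2 1:1, 0 °C; Et3N quench; rapid chromatography on neutral silica
Reagents that add atoms: none
Why: Acid-catalysed SN1 solvolysis of a trityl ether (detritylation), with methanol trapping the trityl cation; catalytic acid, low temperature and the electron-rich, weakly electrophilic 4-hydroxybenzoate carbonyl should keep O2→O3 acyl migration and triene protonation slower than detritylation. No bond to C2 is broken; the descriptor changes from R to S only because the CIP priorities of the two CH2O arms swap when trityl is lost.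

## Compound list

1 | (2E,4E)-octa-2,4-dienal | CCC/C=C/C=C/C=O | starting material
2 | vinylmagnesium bromide | C=C[Mg]Br | starting material
3 | rac-(4E,6E)-deca-1,4,6-trien-3-ol | CCC/C=C/C=C/C(O)C=C | intermediate
4 | triethyl orthoacetate | CC(OCC)(OCC)OCC | starting material
5 | (4E,6E)-3-(1,1-diethoxyethoxy)deca-1,4,6-triene (mixed orthoester, not isolated) | CCC/C=C/C=C/C(C=C)OC(C)(OCC)OCC | intermediate
6 | (4E,6E)-3-[(1-ethoxyethenyl)oxy]deca-1,4,6-triene (ketene acetal, not isolated) | CCC/C=C/C=C/C(C=C)OC(=C)OCC | intermediate
7 | ethyl (4E,6E,8E)-dodeca-4,6,8-trienoate | CCC/C=C/C=C/C=C/CCC(=O)OCC | intermediate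
8 | (4E,6E,8E)-dodeca-4,6,8-trien-1-ol | CCC/C=C/C=C/C=C/CCCO | intermediate
9 | (2R)-2-[(triphenylmethoxy)methyl]oxirane, (R)-glycidyl trityl ether | C1[C@@H](O1)COC(c2ccccc2)(c2ccccc2)c2ccccc2 | starting material
10 | sodium (4E,6E,8E)-dodeca-4,6,8-trien-1-olate (not isolated) | CCC/C=C/C=C/C=C/CCC[O-].[Na+] | intermediate
11 | (2R)-1-[(4E,6E,8E)-dodeca-4,6,8-trien-1-yloxy]-3-(triphenylmethoxy)propan-2-ol | CCC/C=C/C=C/C=C/CCCOC[C@@H](O)COC(c1ccccc1)(c1ccccc1)c1ccccc1 | intermediate
12 | 4-(acetyloxy)benzoyl chloride | CC(=O)Oc1ccc(cc1)C(Cl)=O | starting material
13 | (2R)-1-[(4E,6E,8E)-dodeca-4,6,8-trien-1-yloxy]-3-(triphenylmethoxy)propan-2-yl 4-(acetyloxy)benzoate | CCC/C=C/C=C/C=C/CCCOC[C@@H](OC(=O)c1ccc(OC(C)=O)cc1)COC(c1ccccc1)(c1ccccc1)c1ccccc1 | intermediate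
14 | (2R)-1-[(4E,6E,8E)-dodeca-4,6,8-trien-1-yloxy]-3-(triphenylmethoxy)propan-2-yl 4-hydroxybenzoate | CCC/C=C/C=C/C=C/CCCOC[C@@H](OC(=O)c1ccc(O)cc1)COC(c1ccccc1)(c1ccccc1)c1ccccc1 | intermediate
15 | (2S)-1-[(4E,6E,8E)-dodeca-4,6,8-trien-1-yloxy]-3-hydroxypropan-2-yl 4-hydroxybenzoate | CCC/C=C/C=C/C=C/CCCOC[C@H](CO)OC(=O)c1ccc(O)cc1 | target

## Step count and least certain steps

Total step count: 7. Longest linear sequence: 7 steps (1 → 3 → 7 → 8 → 11 → 13 → 14 → 15).

**Step 2 (key step).** What may go wrong:
- acid-promoted ionisation of the doubly allylic C–O bond of 3 or 5, leading to allylic transposition or elimination before the sigmatropic shift;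
- a competing [3,3] shift through the dienyl arm;
- thermal cycloaddition or oligomerisation of the triene at 140 °C;
- partial loss of E geometry.

Fallback, setting out from 1 and returning at 8: the C4=C5 bond is made by a Julia–Kocienski olefination instead. Commercial 4-[(tert-butyldimethylsilyl)oxy]butan-1-ol is coupled with 1-phenyl-1H-tetrazole-5-thiol under Mitsunobu conditions to give 5-({4-[(tert-butyldimethylsilyl)oxy]butyl}sulfanyl)-1-phenyl-1H-tetrazole F1. Oxidation (mCPBA, NaHCO3) gives 5-({4-[(tert-butyldimethylsilyl)oxy]butyl}sulfonyl)-1-phenyl-1H-tetrazole F2. Metalation of F2 with KHMDS in DME at −60 °C and addition of 1 should give tert-butyl[(4E,6E,8E)-dodeca-4,6,8-trien-1-yloxy]dimethylsilane F3, and TBAF then gives 8.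

**Step 7.** What may go wrong: acid-catalysed O2→O3 acyl migration through the cyclic orthoacid once O3–H is free, during the reaction or on silica, and protonation of the triene with isomerisation or methanol addition.

Fallback, setting out from 11 and returning at 15: the trityl group is removed before any ester is present, and the last unmasking is done with buffered fluoride. Detritylation of 11 (TsOH, MeOH/CH2Cl2) gives (2S)-3-[(4E,6E,8E)-dodeca-4,6,8-trien-1-yloxy]propane-1,2-diol F4. Primary-selective silylation (TBSCl, imidazole, 0 °C) gives (2R)-1-{[tert-butyl(dimethyl)silyl]oxy}-3-[(4E,6E,8E)-dodeca-4,6,8-trien-1-yloxy]propan-2-ol F5. Acylation with 12 (pyridine, DMAP) gives (2R)-1-{[tert-butyl(dimethyl)silyl]oxy}-3-[(4E,6E,8E)-dodeca-4,6,8-trien-1-yloxy]propan-2-yl 4-(acetyloxy)benzoate F6. Pyrrolidine gives (2R)-1-{[tert-butyl(dimethyl)silyl]oxy}-3-[(4E,6E,8E)-dodeca-4,6,8-trien-1-yloxy]propan-2-yl 4-hydroxybenzoate F7, and HF·pyridine in THF/pyridine at 0 °C gives 15.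

**Step 4.** What may go wrong: slow epoxide opening at a temperature the reagents tolerate, with competing attack of the product secondary alkoxide on a second epoxide molecule (oligomerisation) and incomplete use of 8.

Fallback, setting out from 8 and returning at 11: the polarity of the ether formation is reversed. Mesylation of 8 (MsCl, Et3N) gives (4E,6E,8E)-dodeca-4,6,8-trien-1-yl methanesulfonate F8. Displacement by the sodium alkoxide of commercial (R)-solketal in DMF gives (4R)-4-{[(4E,6E,8E)-dodeca-4,6,8-trien-1-yloxy]methyl}-2,2-dimethyl-1,3-dioxolane F9. Aqueous acetic acid gives the diol F4 described under step 7, and primary-selective tritylation (TrCl, pyridine) gives 11.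

## Further compounds

F1 | step 2 | 5-({4-[(tert-butyldimethylsilyl)oxy]butyl}sulfanyl)-1-phenyl-1H-tetrazole | CC(C)(C)[Si](C)(C)OCCCCSc1nnnn1-c1ccccc1
F2 | step 2 | 5-({4-[(tert-butyldimethylsilyl)oxy]butyl}sulfonyl)-1-phenyl-1H-tetrazole | CC(C)(C)[Si](C)(C)OCCCCS(=O)(=O)c1nnnn1-c1ccccc1
F3 | step 2 | tert-butyl[(4E,6E,8E)-dodeca-4,6,8-trien-1-yloxy]dimethylsilane | CCC/C=C/C=C/C=C/CCCO[Si](C)(C)C(C)(C)C
F4 | step 7 | (2S)-3-[(4E,6E,8E)-dodeca-4,6,8-trien-1-yloxy]propane-1,2-diol | CCC/C=C/C=C/C=C/CCCOC[C@@H](O)CO
F5 | step 7 | (2R)-1-{[tert-butyl(dimethyl)silyl]oxy}-3-[(4E,6E,8E)-dodeca-4,6,8-trien-1-yloxy]propan-2-ol | CCC/C=C/C=C/C=C/CCCOC[C@@H](O)CO[Si](C)(C)C(C)(C)C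
F6 | step 7 | (2R)-1-{[tert-butyl(dimethyl)silyl]oxy}-3-[(4E,6E,8E)-dodeca-4,6,8-trien-1-yloxy]propan-2-yl 4-(acetyloxy)benzoate | CCC/C=C/C=C/C=C/CCCOC[C@@H](OC(=O)c1ccc(OC(C)=O)cc1)CO[Si](C)(C)C(C)(C)C
F7 | step 7 | (2R)-1-{[tert-butyl(dimethyl)silyl]oxy}-3-[(4E,6E,8E)-dodeca-4,6,8-trien-1-yloxy]propan-2-yl 4-hydroxybenzoate | CCC/C=C/C=C/C=C/CCCOC[C@@H](OC(=O)c1ccc(O)cc1)CO[Si](C)(C)C(C)(C)C
F8 | step 4 | (4E,6E,8E)-dodeca-4,6,8-trien-1-yl methanesulfonate | CCC/C=C/C=C/C=C/CCCOS(C)(=O)=O
F9 | step 4 | (4R)-4-{[(4E,6E,8E)-dodeca-4,6,8-trien-1-yloxy]methyl}-2,2-dimethyl-1,3-dioxolane | CCC/C=C/C=C/C=C/CCCOC[C@@H]1COC(C)(C)O1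
A1 | alternative 1 | (4-hydroxybutyl)triphenylphosphonium bromide | OCCCC[P+](c1ccccc1)(c1ccccc1)c1ccccc1.[Br-]
A2 | alternative 1 | (4Z,6E,8E)-dodeca-4,6,8-trien-1-ol | CCC/C=C/C=C/C=C\CCCO
A3 | alternative 2 | (1E,3E,5E)-1-iodonona-1,3,5-triene | CCC/C=C/C=C/C=C/I
A4 | alternative 2 | (2R)-1-(prop-2-en-1-yloxy)-3-(triphenylmethoxy)propan-2-ol | C=CCOC[C@@H](O)COC(c1ccccc1)(c1ccccc1)c1ccccc1
A5 | alternative 3 | oxetan-3-yl 4-hydroxybenzoate | O=C(OC1COC1)c1ccc(O)cc1
A6 | alternative 3 | 4-(2,6,7-trioxabicyclo[2.2.1]heptan-1-yl)phenol | Oc1ccc(cc1)C12OCC(CO1)O2
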